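I start from an easy count: each target takes up one second substrate, and the flasks asked about all carry 0.500 equiv of it on the starting material, some of them by a feed.

| flask | starting material | second substrate | free enzyme | remark | time |
|---|---|---|---|---|---|
| teal | 14 mM | 0.50 equiv | 0.037 mol% | run made earlier |  |
| grey | 14 mM | 0.70 equiv | 0.037 mol% | run made earlier |  |
| ochre | 14 mM | 1.1 equiv | 0.037 mol% | run made earlier |  |
| green | 14 mM | 0.50 equiv | 0.018 mol% | run made earlier |  |
| Monday's | 14 mM | 0.500 equiv | 0.037 mol% | everything together at the start | 2.0 h |
| Sunday's | 14 mM (fed, over 80 min) | 0.500 equiv | 0.037 mol% | all else is in the flask from the start; the feed brings no volume worth counting | 2.0 h |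
| Wednesday's | 14 mM (fed, over 20 min) | 0.500 equiv | 0.037 mol% | all else is in the flask from the start; the feed brings no volume worth counting | 2.0 h |
| Tuesday's | 14 mM | 0.500 equiv (fed, over 80 min) | 0.037 mol% | all else is in the flask from the start; the feed brings no volume worth counting | 2.0 h |

teal run (percent of the starting material charged)

| time / min | target / % | starting material / % |
|---|---|---|
| 5.00 | 5.9 | 93.3 |
| 15.0 | 18.1 | 79.3 |
| 25.0 | 30.3 | 70.8 |
| 40.0 | 42.0 | 58.5 |
| 60.0 | 50.3 | 51.7 |
| 80.0 | 49.8 | 51.4 |

grey run (percent of the starting material charged)

| time / h | target / % | starting material / % |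
|---|---|---|
| 0.167 | 14.0 | 86.4 |
| 0.500 | 38.7 | 63.0 |
| 0.833 | 53.4 | 45.5 |
| 1.33 | 65.4 | 34.8 |
| 2.00 | 69.8 | 28.9 |
| 2.50 | 70.4 | 28.7 |

ochre run (percent of the starting material charged)

| time / h | target / % | starting material / % |
|---|---|---|
| 0.200 | 17.5 | 83.0 |
| 0.333 | 28.1 | 71.6 |
| 0.500 | 40.0 | 58.8 |
| 0.833 | 60.7 | 39.9 |
| 1.33 | 77.3 | 22.2 |
| 2.50 | 95.9 | 2.7 |

green run (percent of the starting material charged)

| time / h | target / % | starting material / % |
|---|---|---|
| 0.200 | 8.8 | 92.0 |
| 0.333 | 13.5 | 85.6 |
| 0.667 | 24.9 | 76.1 |
| 1.33 | 40.9 | 58.2 |
| 2.50 | 49.2 | 51.3 |

(each reading ± 1 percentage point)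

- the earlier runs were read with a standard deviation of 1 percentage point
- steps under discussion: starting material + free enzyme <-> first complex; first complex <-> loaded enzyme + first product; second substrate + loaded enzyme <-> second complex; second complex -> free enzyme + target

* which flask leads in amount of target, in percent of the starting material charged ("all alike" within 1.5 percentage points) (Monday's / Sunday's / Wednesday's / Tuesday's / all alike)
* how much target is there at the end, in percent of the starting material charged: Monday's
* how much target is there at the end, in percent of the starting material charged: Sunday's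
* how much target is there at the end, in percent of the starting material charged: Wednesday's
* how much target is there at the end, in percent of the starting material charged: Tuesday's

The teal run looks contradictory. At 80.0 min it reads 49.8 % target with 51.4 % starting material still in it, yet the green run, with 0.018 mol% of free enzyme against 0.037 mol%, climbs to 49.2 % by 2.50 h, so lost enzyme doesn't show. The grey run clears this up: on 0.70 equiv it reads 70.4 % at 2.50 h, so the level at which a run ends follows the second substrate, the limiting reagent, and I call that level the ceiling.

What remains is whether a flask reaches its ceiling in 2.0 h. I replace the teal curve by its mean rate, 42.0 % in 40.0 min. The ceiling, read as 49.8 %, divided by that mean rate is 47.4 min; I call this the fill time, the time to reach the ceiling at the mean rate. The line errs on the short side: the teal run first reads near the ceiling at 60.0 min, 12.6 min after the fill time, and that reading carries a scatter of 1 percentage point. The slow feeds last longer than the fill time, so I let the enzyme keep pace with them. The 40.0 min after such a feed are 0.844 of a fill time, so I expect Sunday's and Tuesday's just under the ceiling.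

The forecast says all alike, with 49.9 % for Monday's, 49.4 % for Sunday's, 49.8 % for Wednesday's and 48.5 % for Tuesday's, on the ground that “Every run stops at the second substrate's stoichiometric limit”. The flasks give all alike: 50.0 %, 49.8 %, 50.0 % and 49.7 %, in that order.

    starting material + free enzyme ⇌ first complex (K = 170 M⁻¹, k = 150 M⁻¹ s⁻¹)
    first complex ⇌ loaded enzyme + first product (K = 0.00580 M, k = 13.0 s⁻¹)
    second substrate + loaded enzyme ⇌ second complex (K = 1200 M⁻¹, k = 2600 M⁻¹ s⁻¹)
    second complex → free enzyme + target (k = 1.30 s⁻¹)

So a feed changes the path here, not the yield. At 1.33 h, the end of its feed, Tuesday's stands at 41.8 % target. At 2.00 h Tuesday's stands at 49.7 %. Monday's, stopped at 47.7 min, close to the fill time, lies 5 points off its answer. The neighbour of Monday's with 0.200 equiv of second substrate takes the same reckoning: the fill time scales with that charge to 19.0 min, shorter than 2.0 h. That flask reads 20.0 % target, with 80.0 % starting material still in it.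

(The numbers in the tables were computed for substances that don't exist; scatter was added.)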